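## Analysis of the target

Compound 29 (C24H14O11) contains four benzene rings. Ring A, a 3,5-dihydroxyphenyl group, is bound through an ether oxygen to ring B; rings B and C are bridged by two oxygens into a dibenzo-1,4-dioxin; rings C and D are joined by one C–C bond and one oxygen into a dibenzofuran. Positions are named with dibenzofuran numbers for rings D and C (ring D: C1–C4 and C4a; furan oxygen O5; ring C: C5a, C6–C9, C9a; biaryl bond C9a–C9b) and b1–b6 for ring B. Hydroxyls sit on C1, C3, C7, b2 and b4; the dioxin oxygens O8 and O9 link C8 to b6 and C9 to b5; b1 carries the ring A ether; C6 and b3 are CH. There is no stereocentre, so every selectivity problem is one of position. The seven free phenols on very electron-rich rings are oxidized easily, above all in base, and are therefore carried as ethers until the last step. The synthesis is hard because oxygens of the same kind must be told apart: which two of the three neighbouring oxygens of ring C enter the dioxin (C8 and C9, not C7), how the unsymmetrical ring B is oriented on it (b6 on O8), and where ring A goes. The plan rests on ring D: its oxygens on C1, C3 and C4a alternate with carbon as in a triketide, and it hangs on ring C through the single carbon C9b. A 2-arylphloroglucinol is symmetric about that bond, so ring D can be folded from an open chain on a finished ring C, and the furan closure needs no choice between the two ortho hydroxyls.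

## Retrosynthetic reasoning

29 to 28. All seven hydroxyls are unmasked together from heptamethyl ether 28. Methyl is the one group that survives strong base, copper and peracid, and six of the seven methyl groups come with starting materials 1, 19 and 27. The forward step must cleave alkyl–oxygen bonds only and leave the five aryl–oxygen–aryl bonds.

28 to 26 and 27. The ring A ether is cut between its oxygen and ring A. The oxygen then stays on b1 as the phenol of 26, and ring A comes from the symmetric iodide 27, so ring A poses no positional question. Cutting on the other side would need a leaving group on the fully substituted, electron-rich ring B. The forward step is an O-arylation of a phenol with two ortho substituents.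

26 to 24. The b1 hydroxyl is traced back to a formyl group. That carbon is excised oxidatively in the forward sense. It is wanted because it is the only activating group for building the dioxin and because it marks b1 as different from b4.

24 to 18 and 22. Both dioxin bonds are cut on the ring B side, O8–b6 and O9–b5. Ring C keeps its own oxygens, which come from 1, and acts twice as nucleophile. Ring B (22) carries two different leaving groups: fluoride next to the formyl group for substitution by O8, and bromide for a copper-mediated closure by O9. Two different bond formations in a fixed order decide the orientation of ring B. Cutting on the ring C side would put two leaving groups on a ring with four donor substituents.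

22 to 21 to 19. The C–Br and C–CHO bonds are cut in turn; both are made by electrophilic substitution, directed by the two methoxy groups of symmetric 19.

18 to 16. Two O–CH3 bonds of ring C are cut, at C8 and C9. This is where the three neighbouring oxygens of ring C are told apart. The ethers on C8 and C9 each have two ortho neighbours (C9 lies in the bay facing ring D) and are twisted out of the ring plane; the ether on C7 has a free ortho position and stays conjugated. The forward step must exploit that difference.

16 to 15 to 13. The ring D hydroxyls are capped, and the furan bond C4a–O5 is cut back to a biaryl. That bond is chosen because C4a belongs to a 1,3,5-trioxygenated ring and can be attacked in its keto form. The oxygen comes from ring C, where it is held as the benzyl ether of 13 and is the only free hydroxyl of ring C after hydrogenolysis (14).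

13 to 11, the key disconnection. Ring D is opened between the aryl-bearing carbon C9b and a neighbouring oxygen-bearing carbon; in the chain these are the benzylic C-6 and the ester C-1 of 11. This brings all six carbons and three oxygens of ring D from a linear chain. The hindered biaryl bond is never made by coupling two rings: it already exists as the unhindered benzylic bond of 11. The forward reaction must acylate carbon rather than oxygen and then aromatize.

11 to 8 and 9. The chain is cut between C-4 and C-5 into arylacetyl chloride 8 and 9, a four-carbon β-keto ester equivalent that reacts at its terminal carbon without base.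

8 to 7 to 5 to 3 to 1 and 2. The acid chloride comes from acid 7. The benzyl group is put on the phenol oxygen when lactone 5 is opened. The lactone comes from mandelic acid 3 by removal of the benzylic hydroxyl. The aryl–carbon bond is made from 1 and 2; 1 is symmetric and its para position is blocked, so only one ortho product can form.

## Alternatives that were turned down

Alternative 1: The dibenzofuran is cut at the furan O–C bond on the ring C side and at the biaryl bond. In the forward step a fluoride source releases an aryne from silyl triflate A3, the phenoxide of A2 adds to it, and a palladium catalyst inserts into the C–I bond and closes onto the ortho C–H of the new ring to give A1. A1 is the same compound as 16. On step count this alternative is stronger: it reaches in one pot what the chosen route reaches in eight steps, both partners are symmetric where it matters, and its reaction types are precedented while step 6 is not. Against it: A2 and A3 must first be made in several steps each, which cuts the gain to perhaps three or four steps. The palladium step has to form the bay with two methoxy groups facing each other. The aryl anion formed after addition to the aryne can be quenched before the metal acts. In its place the chosen strategy makes the aryl–aryl bond before it is hindered and uses no precious metal on the main line. Above all it delivers ring D with free hydroxyls next to a fully etherified ring C (13, 15), the only stage at which the oxygens of the two rings differ chemically; the reserve plan for step 9 uses exactly that difference.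

Alternative 2: The dioxin is cut at the O–b5 bond. The precursor is spiroketal dienone A5 (racemic at the spiro carbon), in which the carbon that becomes b6 carries both O8 and O9. Under acid one aryloxy oxygen shifts to the neighbouring carbon, the five-membered dioxole grows into the dioxin and ring B rearomatizes to A4. A4 is the same compound as 26. In its favour: ring B enters as a plain phenol without halogen or copper, and the b1 hydroxyl arises by itself from the dienone carbonyl, so steps 10 to 13 would be replaced by about two. Against it: the orientation of ring B depends on which of two nearly equal ketal C–O bonds ionizes. Only migration of O9 gives A4; migration of O8 gives the isomer. Other shifts of the dienone and hydrolysis of the ketal compete. The alternative also still needs catechol 18, so it replaces only the late stage and leaves ring D unsolved. The chosen route fixes the orientation by two different bond formations in a set order.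

Alternative 3: Ring B is cut at a ring C–C bond. Heating cyclobutenone A7 (racemic) opens it to a dienylketene, whose six-electron electrocyclization closes ring B as phenol A6. A6 carries ring A on b1 and a different group on every oxygen. On this point the alternative is stronger than the chosen route, which attaches ring A late to a hindered phenol and differentiates b1 only through a formyl group. Against it: in A6 the dioxin oxygens sit on ring B, so ring C would have to be the double electrophile at C8 and C9. That means two leaving groups on a ring with four donors, two copper couplings, and an open orientation problem. The mixed squarate behind A7 takes several steps, and rings C and D are not addressed. The chosen strategy keeps the nucleophilic oxygens on ring C, where they come free with 1.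

Key step: step 6

## Route

Remarks on the chemistry: 9 is taken as the purchased reagent (mixture of double-bond isomers, which react alike). 2 is used as its monohydrate. 3 is racemic and its stereocentre disappears in step 2. The chain of 11 is numbered from the ester carbon C-1 to the benzylic carbon C-6.

Step 1
Reactants: 1 3,4,5-trimethoxyphenol; 2 glyoxylic acid
Product: 3 (±)-2-hydroxy-2-(2-hydroxy-4,5,6-trimethoxyphenyl)acetic acid
Conditions: 2 (1.1 equiv), NaOH (2.2 equiv), H2O, 0 °C → rt; then HCl to pH 2, 0 °C
Reagents that add atoms: none
Why: Ortho-hydroxyalkylation of a phenoxide by glyoxylate (Friedel–Crafts-type addition); the two ortho positions of 1 are equivalent and the para position is blocked. In alkali the mandelate does not ionize, so a second arylation is avoided; the new stereocentre is formed racemic and is removed in step 2.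

Step 2
Reactants: 3 (±)-2-hydroxy-2-(2-hydroxy-4,5,6-trimethoxyphenyl)acetic acid
Product: 5 4,5,6-trimethoxy-1-benzofuran-2(3H)-one, via hydroxy acid 4 (not isolated)
Conditions: H2 (3 bar), 10% Pd/C, AcOH, H2SO4 (cat.), 60 °C; filter; toluene, reflux, Dean–Stark trap
Reagents that add atoms: none
Why: Catalytic hydrogenolysis of the benzylic C–OH bond of a mandelic acid, made easy by the electron-rich ring; the ortho-hydroxyarylacetic acid 4 then closes to the five-membered lactone when water is removed.

Step 3
Reactants: 5 4,5,6-trimethoxy-1-benzofuran-2(3H)-one
Product: 7 2-[2-(benzyloxy)-4,5,6-trimethoxyphenyl]acetic acid, via benzyl ester 6 (not isolated)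
Conditions: KOH (powdered, 4 equiv), DMSO, rt; BnBr (2.3 equiv), rt; then H2O–MeOH, 60 °C; HCl to pH 2
Reagents that add atoms: benzyl bromide BrCc1ccccc1; potassium hydroxide [K+].[OH-]
Why: Hydroxide first opens the lactone to the dianion of 4, so the methylene group is no longer enolizable; Williamson alkylation in a dipolar aprotic solvent then takes place on the two oxygens. The excess hydroxide saponifies ester 6 and leaves the benzyl ether.

Step 4
Reactants: 7 2-[2-(benzyloxy)-4,5,6-trimethoxyphenyl]acetic acid
Product: 8 2-[2-(benzyloxy)-4,5,6-trimethoxyphenyl]acetyl chloride
Conditions: (COCl)2 (1.3 equiv), DMF (cat.), CH2Cl2, 0 °C → rt; evaporate, use at once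
Reagents that add atoms: oxalyl chloride ClC(=O)C(=O)Cl
Why: Acid chloride formation through the chloroiminium catalyst under neutral conditions; low temperature and immediate use keep the ortho ether oxygen from attacking the acyl chloride.

Step 5
Reactants: 8 2-[2-(benzyloxy)-4,5,6-trimethoxyphenyl]acetyl chloride; 9 1-methoxy-1,3-bis(trimethylsilyloxy)buta-1,3-diene
Product: 11 methyl 6-[2-(benzyloxy)-4,5,6-trimethoxyphenyl]-3,5-dioxohexanoate, via silyl enol ether 10 (not isolated)
Conditions: 9 (1.5 equiv), CH2Cl2, −78 °C → rt; then HCl (1 M), THF, 0 °C
Reagents that add atoms: none
Why: The bis(silyl) dienol ether is acylated at its terminal carbon by the acid chloride (vinylogous Mukaiyama-type C-acylation) without any base, so the arylacetyl chloride cannot form a ketene. Loss of chlorotrimethylsilane and acidic hydrolysis of 10 give the 3,5-dioxo ester.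

Step 6
Reactants: 11 methyl 6-[2-(benzyloxy)-4,5,6-trimethoxyphenyl]-3,5-dioxohexanoate
Product: 13 2-[2-(benzyloxy)-4,5,6-trimethoxyphenyl]benzene-1,3,5-triol, via cyclohexane-1,3,5-trione 12 (not isolated)
Conditions: KOtBu (4 equiv), DMF, 0 → 70 °C, argon; then HCl (1 M), 0 °C
Reagents that add atoms: none
Why: Proposed new method: with excess KOtBu the resting state of 11 is the bis-enolate at C-2 and C-4, but proton exchange gives a small share of the dianion deprotonated at C-4 and at the benzylic C-6, in which the ester is not enolized; its terminal benzylic carbon adds to the ester carbonyl, methoxide leaves, and trione 12 is deprotonated and tautomerizes to the aromatic triol, so that the C–C bond formation cannot revert. The closest known reaction types are the acylation of 1,3-diketone dianions by esters at their terminal carbon, the Claisen cyclization of 3,5,7-triketo esters to acylphloroglucinols and the Dieckmann-type closure of 6-aryl-5-oxohexanoates to 2-arylcyclohexane-1,3-diones; a 3,5-dioxo ester that closes through a carbon activated by one ketone and an aryl group only has not been shown. Ring D is closed in a 6-(enolendo)-exo-trig mode. No stereocentre is formed. The step needs acylation at carbon C-6 in place of the C-5 oxygen, which would give a 4-hydroxy-2-pyranone, and ring closure in place of condensation between two chains. Potassium in DMF does not chelate the 1,3-diketonate, so the chain is free to take the extended (W) shape that puts C-6 and not the C-5 oxygen next to the ester, and a dianion of this kind reacts at its terminal carbon. With excess base every species other than this dianion has its ester switched off by enolization at C-2, which also closes the pyranone path, and the two ortho substituents of ring C shield the C-5 ketone and C-6 from a second chain. The benzyl ether keeps the ring C oxygen from adding to the C-5 ketone.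

Step 7
Reactants: 13 2-[2-(benzyloxy)-4,5,6-trimethoxyphenyl]benzene-1,3,5-triol
Product: 15 7,8,9-trimethoxydibenzo[b,d]furan-1,3-diol, via biaryl tetraol 14 (not isolated)
Conditions: H2 (1 bar), 10% Pd/C, EtOAc–MeOH, rt; filter under argon, evaporate; then AcOH, HCl (cat.), 80 °C
Reagents that add atoms: none
Why: Hydrogenolysis frees the one ring C hydroxyl ortho to the biaryl bond; under mild acid it adds to the keto tautomer of the phloroglucinol ring (5-exo-trig) and water is lost, a cyclodehydration of a 2,2'-dihydroxybiaryl. The two ortho carbons of ring D are equivalent, and mild acid avoids the other closure, in which a ring D hydroxyl would displace the neighbouring methoxy group of ring C.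

Step 8
Reactants: 15 7,8,9-trimethoxydibenzo[b,d]furan-1,3-diol
Product: 16 1,2,3,7,9-pentamethoxydibenzo[b,d]furan
Conditions: Me2SO4 (3 equiv), K2CO3 (4 equiv), acetone, reflux
Reagents that add atoms: dimethyl sulfate COS(=O)(=O)OC
Why: Williamson O-methylation of the two ring D phenols; a hard electrophile with a weak base in acetone alkylates phloroglucinol-type phenoxides on oxygen, not on carbon.

Step 9
Reactants: 16 1,2,3,7,9-pentamethoxydibenzo[b,d]furan
Product: 18 3,7,9-trimethoxydibenzo[b,d]furan-1,2-diol, via cyclic chloroborate 17 (not isolated)
Conditions: BCl3 (3 equiv, 1 M in CH2Cl2), CH2Cl2, −78 → 0 °C; then MeOH, H2O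
Reagents that add atoms: none
Why: Lewis-acid cleavage of aryl methyl ethers starts at the methoxy groups that are twisted out of the ring plane, here the central one on C8 and its bay neighbour on C9; once one is cleaved, the boron on that oxygen chelates and cleaves the other, and the five-membered chloroborate 17 stops further reaction at low temperature. The coplanar ethers on C7, C1 and C3 should survive, and aqueous work-up frees the catechol (free hydroxyls on C8 and C9).

Step 10
Reactants: 19 1-fluoro-3,5-dimethoxybenzene
Product: 21 2-fluoro-4,6-dimethoxybenzaldehyde, via iminium chloride 20 (not isolated)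
Conditions: POCl3 (1.2 equiv), DMF, 0 → 70 °C; then NaOAc, H2O, rt
Reagents that add atoms: N,N-dimethylformamide CN(C)C=O; water O
Why: Vilsmeier–Haack formylation; the bulky chloroiminium ion attacks the position para to one methoxy group and ortho to the other, next to fluorine, in preference to the position between the two methoxy groups.

Step 11
Reactants: 21 2-fluoro-4,6-dimethoxybenzaldehyde
Product: 22 3-bromo-2-fluoro-4,6-dimethoxybenzaldehyde
Conditions: NBS (1.05 equiv), MeCN, 0 °C → rt
Reagents that add atoms: N-bromosuccinimide O=C1CCC(=O)N1Br
Why: Electrophilic aromatic bromination; C3 is para to one methoxy group and ortho to the other, whereas C5 lies between both methoxy groups, one of which is pushed toward C5 by the formyl group. Bromine should therefore enter next to fluorine.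

Step 12
Reactants: 18 3,7,9-trimethoxydibenzo[b,d]furan-1,2-diol; 22 3-bromo-2-fluoro-4,6-dimethoxybenzaldehyde
Product: 24 pentacyclic dioxin aldehyde with CHO on b1 and OMe on b2/b4/C1/C3/C7, via diaryl ether 23 (not isolated)
Conditions: Cs2CO3 (2.5 equiv), DMF, 80 °C, argon; then CuI (20 mol %), N,N-dimethylglycine (40 mol %), 110 °C
Reagents that add atoms: none
Why: Nucleophilic aromatic substitution of the fluoride ortho to the formyl group by O8, the more acidic and less hindered catechol oxygen, then intramolecular Ullmann ether synthesis between the bay hydroxyl O9 and the neighbouring bromide (six-membered ring). The bromide is meta to the formyl group and does not react before copper is added, so the order of the two events sets the orientation of ring B.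

Step 13
Reactants: 24 pentacyclic dioxin aldehyde with CHO on b1
Product: 26 pentacyclic phenol with OH on b1 and OMe on b2/b4/C1/C3/C7, via aryl formate 25 (not isolated)
Conditions: mCPBA (1.3 equiv), NaHCO3, CH2Cl2, 0 °C → rt; then K2CO3 (cat.), MeOH, rt
Reagents that add atoms: 3-chloroperoxybenzoic acid OOC(=O)c1cccc(Cl)c1
Why: Baeyer–Villiger oxidation of a benzaldehyde flanked by two oxygen substituents goes by aryl migration to the formate (Dakin-type outcome), which methanolysis cleaves to the phenol.

Step 14
Reactants: 26 pentacyclic phenol with OH on b1; 27 1-iodo-3,5-dimethoxybenzene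
Product: 28 heptamethyl ether of 29
Conditions: CuI (10 mol %), picolinic acid (20 mol %), K3PO4 (2 equiv), DMSO, 90 °C, argon
Reagents that add atoms: none
Why: Copper-catalysed Ullmann-type O-arylation of a phenol with an aryl iodide; the picolinic acid system is suited to phenols with two ortho substituents, and exclusion of air protects the para-alkoxyphenol from oxidation.

Step 15
Reactants: 28 heptamethyl ether of 29
Product: 29 target compound CNP0256302.0
Conditions: BBr3 (14 equiv), CH2Cl2, −78 °C → rt; then MeOH, H2O, 0 °C, argon
Reagents that add atoms: none
Why: Exhaustive Lewis-acid cleavage of the seven aryl methyl ethers by bromide attack on the boron-complexed methyl groups; the diaryl ether, dioxin and furan C–O bonds have no alkyl carbon to attack and stay intact.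

## Compound list

1 | 3,4,5-trimethoxyphenol | COc1cc(O)cc(OC)c1OC | starting material
2 | glyoxylic acid (oxoacetic acid, used as monohydrate) | OC(=O)C=O | starting material
3 | (±)-2-hydroxy-2-(2-hydroxy-4,5,6-trimethoxyphenyl)acetic acid (racemic) | COc1cc(O)c(C(O)C(=O)O)c(OC)c1OC | intermediate
4 | 2-(2-hydroxy-4,5,6-trimethoxyphenyl)acetic acid | COc1cc(O)c(CC(=O)O)c(OC)c1OC | intermediate
5 | 4,5,6-trimethoxy-1-benzofuran-2(3H)-one | COc1cc2OC(=O)Cc2c(OC)c1OC | intermediate
6 | benzyl 2-[2-(benzyloxy)-4,5,6-trimethoxyphenyl]acetate | COc1cc(OCc2ccccc2)c(CC(=O)OCc2ccccc2)c(OC)c1OC | intermediate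
7 | 2-[2-(benzyloxy)-4,5,6-trimethoxyphenyl]acetic acid | COc1cc(OCc2ccccc2)c(CC(=O)O)c(OC)c1OC | intermediate
8 | 2-[2-(benzyloxy)-4,5,6-trimethoxyphenyl]acetyl chloride | COc1cc(OCc2ccccc2)c(CC(=O)Cl)c(OC)c1OC | intermediate
9 | 1-methoxy-1,3-bis(trimethylsilyloxy)buta-1,3-diene (mixture of double-bond isomers) | COC(O[Si](C)(C)C)=CC(=C)O[Si](C)(C)C | starting material
10 | methyl 6-[2-(benzyloxy)-4,5,6-trimethoxyphenyl]-5-oxo-3-(trimethylsilyloxy)hex-2-enoate (double-bond geometry not fixed) | COC(=O)C=C(O[Si](C)(C)C)CC(=O)Cc1c(OCc2ccccc2)cc(OC)c(OC)c1OC | intermediate
11 | methyl 6-[2-(benzyloxy)-4,5,6-trimethoxyphenyl]-3,5-dioxohexanoate | COC(=O)CC(=O)CC(=O)Cc1c(OCc2ccccc2)cc(OC)c(OC)c1OC | intermediate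
12 | 2-[2-(benzyloxy)-4,5,6-trimethoxyphenyl]cyclohexane-1,3,5-trione | COc1cc(OCc2ccccc2)c(C2C(=O)CC(=O)CC2=O)c(OC)c1OC | intermediate
13 | 2-[2-(benzyloxy)-4,5,6-trimethoxyphenyl]benzene-1,3,5-triol | COc1cc(OCc2ccccc2)c(-c2c(O)cc(O)cc2O)c(OC)c1OC | intermediate
14 | 2-(2-hydroxy-4,5,6-trimethoxyphenyl)benzene-1,3,5-triol | COc1cc(O)c(-c2c(O)cc(O)cc2O)c(OC)c1OC | intermediate
15 | 7,8,9-trimethoxydibenzo[b,d]furan-1,3-diol | COc1cc2oc3cc(O)cc(O)c3c2c(OC)c1OC | intermediate
16 | 1,2,3,7,9-pentamethoxydibenzo[b,d]furan (OMe on C1, C3, C7, C8, C9 in the position labels used here) | COc1cc(OC)c2c(c1)oc1cc(OC)c(OC)c(OC)c12 | intermediate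
17 | cyclic chloroborate of 18 (B–Cl bridging O8 and O9 in a five-membered ring) | COc1cc(OC)c2c(c1)oc1cc(OC)c3OB(Cl)Oc3c12 | intermediate
18 | 3,7,9-trimethoxydibenzo[b,d]furan-1,2-diol (free OH on C8 and C9; OMe on C1, C3, C7) | COc1cc(OC)c2c(c1)oc1cc(OC)c(O)c(O)c12 | intermediate
19 | 1-fluoro-3,5-dimethoxybenzene | COc1cc(F)cc(OC)c1 | starting material
20 | N-[(2-fluoro-4,6-dimethoxyphenyl)methylidene]-N-methylmethanaminium chloride | COc1cc(F)c(C=[N+](C)C)c(OC)c1.[Cl-] | intermediate
21 | 2-fluoro-4,6-dimethoxybenzaldehyde | COc1cc(F)c(C=O)c(OC)c1 | intermediate
22 | 3-bromo-2-fluoro-4,6-dimethoxybenzaldehyde | COc1cc(OC)c(C=O)c(F)c1Br | intermediate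
23 | 3-bromo-2-[(1-hydroxy-3,7,9-trimethoxydibenzo[b,d]furan-2-yl)oxy]-4,6-dimethoxybenzaldehyde (ring B bound to O8; O9 free) | COc1cc(OC)c2c(c1)oc1cc(OC)c(Oc3c(C=O)c(OC)cc(OC)c3Br)c(O)c12 | intermediate
24 | pentacyclic dioxin aldehyde: O8–b6 and O9–b5 close the 1,4-dioxin; CHO on b1, OMe on b2 and b4; OMe on C1, C3, C7 | COc1cc(OC)c2c(c1)oc1cc(OC)c3Oc4c(C=O)c(OC)cc(OC)c4Oc3c12 | intermediate
25 | aryl formate of 26 (OCHO on b1) | COc1cc(OC)c2c(c1)oc1cc(OC)c3Oc4c(OC=O)c(OC)cc(OC)c4Oc3c12 | intermediate
26 | pentacyclic phenol: as 24 with OH in place of CHO on b1 | COc1cc(OC)c2c(c1)oc1cc(OC)c3Oc4c(O)c(OC)cc(OC)c4Oc3c12 | intermediate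
27 | 1-iodo-3,5-dimethoxybenzene | COc1cc(I)cc(OC)c1 | starting material
28 | heptamethyl ether of 29: as 26 with a 3,5-dimethoxyphenyl group on the b1 oxygen | COc1cc(OC)c2c(c1)oc1cc(OC)c3Oc4c(Oc5cc(OC)cc(OC)c5)c(OC)cc(OC)c4Oc3c12 | intermediate
29 | CNP0256302.0: ring A 3,5-dihydroxyphenoxy on b1; OH on b2, b4, C7, C1, C3; dioxin oxygens O8–b6 and O9–b5 | Oc1cc(O)cc(Oc2c(O)cc(O)c3c2Oc2c(O)cc4oc5cc(O)cc(O)c5c4c2O3)c1 | target

## Step count and least certain steps

Total: 15 steps. Longest linear sequence: 13 steps (steps 1 to 9 and 12 to 15); steps 10 and 11 form the ring B branch.

Step 6 (key step). The chain may stay as its unreactive bis-enolate, because proton transfer to the benzylic position is too unfavourable beside the two more acidic methylene groups. The ring may also close through the C-5 oxygen (lactonization to a pyranone), or the alkoxide may cleave the chain by retro-Claisen reaction. The fallback gives up the construction of ring D and uses known reactions: 1 is O-arylated with 27 (CuI, picolinic acid, K3PO4, DMSO) to the diaryl ether 5-(3,5-dimethoxyphenoxy)-1,2,3-trimethoxybenzene F1. F1 is then closed by intramolecular dehydrogenative C–H/C–H coupling of a diaryl ether (Pd(OAc)2 cat., pivalic acid, K2CO3, air, 120 °C). Both rings of F1 are symmetric, so only one dibenzofuran can form, and the route is rejoined at 16.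

Step 9. Control over which ethers are cut may be lost: cleavage at C7 in place of C9 would give the wrong catechol, and a fourth cleavage could occur on ring D, because the preference rests only on the twist of the C8 and C9 methoxy groups. The fallback sets out from 15, where ring D still has free hydroxyls. With BCl3 the boron bound to the C1 oxygen lies in the bay beside O9 and should deliver the Lewis acid to that ether, and the C8 ether follows through the five-membered borate; this gives 7-methoxydibenzo[b,d]furan-1,3,8,9-tetrol F2. The catechol of F2 is protected selectively with dichlorodiphenylmethane as the diphenylmethylene ketal F3. The ring D hydroxyls are methylated (Me2SO4, K2CO3) to F4, and hydrogenolysis (H2, Pd/C) removes the ketal and returns to the route at 18.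

Step 12. The order of the two oxygen attacks may be inverted, with the bay oxygen O9 substituting the fluoride first, which would turn ring B round; the copper-mediated closure at a bromide with two ortho substituents may also be slow and lose bromine by reduction. The fallback is meant for the case that O9 leads and uses an electrophile of opposite polarity, starting from 18. In 2,3-dichloro-5-methoxy-1,4-benzoquinone F5 the chlorine para to the methoxy group is displaced first; it is the one that must end on O9, and the second chlorine is activated as well, so no copper is needed. Double addition–elimination (K2CO3, MeCN) should give the dioxin quinone F6, and Na2S2O4 reduces it to the hydroquinone F7. Methylation of the less hindered b4 hydroxyl of F7 (MeI 1 equiv, K2CO3, acetone) comes back to the route at 26.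

Step 14. The coupling may be slow at a phenol flanked by a methoxy group and a dioxin oxygen, and the para-alkoxyphenol may be oxidized under copper catalysis. The fallback changes the bond-forming principle to a metal-free aryl transfer from trivalent iodine, starting from 26. (3,5-Dimethoxyphenyl)(2,4,6-trimethoxyphenyl)iodonium tosylate F8 is made in one pot from 27, mCPBA, TsOH and 1,3,5-trimethoxybenzene. It transfers its less electron-rich aryl group to the potassium phenoxide of 26 (KOtBu, THF, rt to 40 °C) and comes back to the route at 28.

## Further compounds

F1 | step 6 | 5-(3,5-dimethoxyphenoxy)-1,2,3-trimethoxybenzene | COc1cc(Oc2cc(OC)c(OC)c(OC)c2)cc(OC)c1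
F2 | step 9 | 7-methoxydibenzo[b,d]furan-1,3,8,9-tetrol | COc1cc2oc3cc(O)cc(O)c3c2c(O)c1O
F3 | step 9 | diphenylmethylene ketal of F2 across O8 and O9 | COc1cc2oc3cc(O)cc(O)c3c2c2OC(c3ccccc3)(c3ccccc3)Oc12
F4 | step 9 | 1,3-di-O-methyl ether of F3 | COc1cc(OC)c2c(c1)oc1cc(OC)c3OC(c4ccccc4)(c4ccccc4)Oc3c12
F5 | step 12 | 2,3-dichloro-5-methoxycyclohexa-2,5-diene-1,4-dione | COC1=CC(=O)C(Cl)=C(Cl)C1=O
F6 | step 12 | dioxin quinone: O8–b6 and O9–b5, C=O on b1 and b4, OMe on b2 and on C1, C3, C7 | COc1cc(OC)c2c(c1)oc1cc(OC)c3OC4=C(Oc3c12)C(=O)C=C(OC)C4=O
F7 | step 12 | hydroquinone of F6 (OH on b1 and b4) | COc1cc(OC)c2c(c1)oc1cc(OC)c3Oc4c(O)c(OC)cc(O)c4Oc3c12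
F8 | step 14 | (3,5-dimethoxyphenyl)(2,4,6-trimethoxyphenyl)iodonium 4-methylbenzenesulfonate | COc1cc(OC)cc([I+]c2c(OC)cc(OC)cc2OC)c1.Cc1ccc(cc1)S(=O)(=O)[O-]
A1 | alternative 1 | 1,2,3,7,9-pentamethoxydibenzo[b,d]furan (same compound as 16) | COc1cc(OC)c2c(c1)oc1cc(OC)c(OC)c(OC)c12
A2 | alternative 1 | 2-iodo-3,5-dimethoxyphenol | COc1cc(O)c(I)c(OC)c1
A3 | alternative 1 | 3,4,5-trimethoxy-2-(trimethylsilyl)phenyl trifluoromethanesulfonate | COc1cc(OS(=O)(=O)C(F)(F)F)c([Si](C)(C)C)c(OC)c1OC
A4 | alternative 2 | pentamethyl ether of the benzofuro-dibenzodioxin core with free OH on b1 (same compound as 26) | Oc1c(OC)cc(OC)c2c1Oc1c(OC)cc3oc4cc(OC)cc(OC)c4c3c1O2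
A5 | alternative 2 | spiroketal dienone: 2,4-dimethoxycyclohexa-2,4-dienone whose C-6 carries O8 and O9 of the ring C catechol (racemic) | COC1=CC(OC)=CC2(Oc3c(OC)cc4oc5cc(OC)cc(OC)c5c4c3O2)C1=O
A6 | alternative 3 | 2-(3,5-dimethoxyphenoxy)-5-ethoxy-3-isopropoxy-4-(triethylsilyloxy)phenol | CCOc1cc(O)c(Oc2cc(OC)cc(OC)c2)c(OC(C)C)c1O[Si](CC)(CC)CC
A7 | alternative 3 | 2-(3,5-dimethoxyphenoxy)-4-(1-ethoxyvinyl)-3-isopropoxy-4-(triethylsilyloxy)cyclobut-2-en-1-one (racemic) | CCOC(=C)C1(O[Si](CC)(CC)CC)C(OC(C)C)=C(Oc2cc(OC)cc(OC)c2)C1=O
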